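**Plan**

- Retrosynthesis: the six O–benzyl bonds of the protected target 13 are cut last; the flavone C2''=C3'' double bond is taken back to the single bond of the bis-flavanone 12; both C2–C1' aryl bonds are then cut at once, giving bichromone 9 and two molecules of boronic acid 10.
- 9 is cut at the C8–C8' biaryl bond to 8-iodochromone 8, and ring C of 8 at O1–C2 and C2–C3 to iodoacetophenone 5 plus a one-carbon unit, back to phloroacetophenone 1.
- Enabling feature: both rings B are the same 4-oxygenated phenyl group on C2 of a ring C, and the only stereocentre is the benzylic ether carbon C2 of the flavanone ring C, so one reagent can arylate two identical chromone C2 positions in one operation.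
- Forward order: ring A is bought; ring C is closed on the monomer (step 3); two AC units are joined (step 4); both rings B are attached (step 5); one ring C is dehydrogenated (step 6); the benzyl groups are removed (step 7).
- Stereochemistry: C2 (S) comes from ligand-controlled face selection in step 5; the second centre made there (C2'') is erased in step 6, and because two centres are set together the heterochiral diastereomer carries away most minor-face events.

Key step: step 5

Assumption: the target SMILES fixes only C2 (S) and leaves the sense of the hindered 8,8'' axis (four ortho oxygen substituents) open, so 9 is used as the axial racemate and 12–14 are carried as the two axial diastereomers sharing the (2S) centre, separable by chromatography at 12 or 13 if one axial form is wanted.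

**Route**

Step 1
Reactants: 1 2',4',6'-trihydroxyacetophenone; 2 benzyl bromide
Product: 3 4',6'-bis(benzyloxy)-2'-hydroxyacetophenone
Conditions: BnBr (2.1 equiv), K2CO3, DMF, rt
Reagents that add atoms: benzyl bromide, BrCc1ccccc1
Why: Williamson etherification under mild carbonate conditions alkylates the para and one ortho hydroxyl, while the remaining ortho hydroxyl, hydrogen-bonded to the acetyl carbonyl, is too weakly nucleophilic to react.

Step 2
Reactants: 3 4',6'-bis(benzyloxy)-2'-hydroxyacetophenone; 4 benzyltrimethylammonium dichloroiodate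
Product: 5 4',6'-bis(benzyloxy)-2'-hydroxy-3'-iodoacetophenone
Conditions: BnMe3N·ICl2 (1.05 equiv), NaHCO3, CH2Cl2–MeOH, rt
Reagents that add atoms: benzyltrimethylammonium dichloroiodate, C[N+](C)(C)Cc1ccccc1.Cl[I-]Cl
Why: Electrophilic aromatic iodination directed ortho to the free phenol: C3', flanked by OH and one benzyloxy group, is more accessible than C5' between two benzyloxy groups, and one equivalent of the mild dichloroiodate limits di-iodination.

Step 3
Reactants: 5 4',6'-bis(benzyloxy)-2'-hydroxy-3'-iodoacetophenone; 6 N,N-dimethylformamide dimethyl acetal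
Product: 8 5,7-bis(benzyloxy)-8-iodochromen-4-one, via enaminone 7 (not isolated)
Conditions: DMF-DMA, toluene, 100 °C; evaporate; conc. HCl, CH2Cl2, 40 °C
Reagents that add atoms: N,N-dimethylformamide dimethyl acetal, COC(OC)N(C)C
Why: Condensation of the acetyl CH3 with the amide acetal gives the (E)-enaminone 7, and acid then promotes intramolecular conjugate addition of the phenol with loss of dimethylamine (6-endo addition–elimination), the standard enaminone route to 2,3-unsubstituted chromones.

Step 4
Reactants: 8 5,7-bis(benzyloxy)-8-iodochromen-4-one (two molecules)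
Product: 9 5,5',7,7'-tetrakis(benzyloxy)-8,8'-bichromone (axial racemate)
Conditions: activated Cu powder (5 equiv), DMF, 150 °C, Ar
Reagents that add atoms: none
Why: Ullmann reductive homocoupling of an aryl iodide on copper metal, a reaction type established for 8-iodoflavone ethers with the same ortho-oxygen pattern; the base-free medium spares the 2-unsubstituted pyranone.

Step 5
Reactants: 9 5,5',7,7'-tetrakis(benzyloxy)-8,8'-bichromone; 10 4-(benzyloxy)phenylboronic acid (4–5 equiv)
Product: 12 (2S,2''S)-5,5'',7,7''-tetrakis(benzyloxy)-2,2''-bis[4-(benzyloxy)phenyl]-8,8''-bichroman-4,4''-dione, via mono-adduct 11 (not isolated)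
Conditions: Pd(OCOCF3)2 (10 mol%), (R)-t-BuPyOx [(R)-4-tert-butyl-2-(pyridin-2-yl)-4,5-dihydrooxazole] (12 mol%), NH4PF6 (60 mol%), H2O (10 equiv), ClCH2CH2Cl, 60 °C
Reagents that add atoms: 4-(benzyloxy)phenylboronic acid, OB(O)c1ccc(OCc2ccccc2)cc1
Why: A cationic divalent palladium–PyOx complex takes the aryl group from boron, the aryl–palladium bond adds across the chromone C2=C3 bond with aryl going to C2, and the C3 palladium enolate is protonated by water/NH4+, so divalent palladium returns without a redox step and no free enolate arises that could open ring C. The closest known reaction is the Pd(OCOCF3)2/PyOx-catalysed asymmetric conjugate addition of arylboronic acids to chromones giving flavanones, used here once on each half (first to 11, then to 12); no ring is closed. Each C2 stereocentre is set by the ligand, whose tert-butyl group blocks one face of the bound pyranone during insertion; the (R)-ligand is chosen because, by the facial sense established for cyclic enones, the (S)-ligand should deliver aryl to the face that gives (2R) in a flavanone. The step needs exactly one aryl per half and protonation instead of β-hydride elimination: an H-substituted chromone C2 is a good acceptor whereas the saturated flavanone is not, and the protic additives with no added oxidant keep the C3–palladium intermediate from going on to the flavone. Because the two centres are set independently, most minor-face events end in the heterochiral (2R,2''S) diastereomer, which is removed by chromatography, so the (2S,2''S) product should be enantiomerically richer than a single addition would make it.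

Step 6
Reactants: 12 (2S,2''S)-5,5'',7,7''-tetrakis(benzyloxy)-2,2''-bis[4-(benzyloxy)phenyl]-8,8''-bichroman-4,4''-dione
Product: 13 (2S)-5,7-bis(benzyloxy)-2-[4-(benzyloxy)phenyl]-8-{5,7-bis(benzyloxy)-2-[4-(benzyloxy)phenyl]-4-oxo-4H-chromen-8-yl}chroman-4-one
Conditions: DDQ (0.6–0.7 equiv), 1,4-dioxane, 100 °C, stopped at partial conversion; recovered 12 resubmitted
Reagents that add atoms: none
Why: Quinone dehydrogenation of a flavanone to a flavone (hydride abstraction at C2, activated by the ring oxygen and the 4-alkoxyphenyl group, then proton loss from C3); the halves are insulated by the twisted biaryl, so a deficit of DDQ at low conversion should favour mono-flavone 13 over the bis-flavone, and the untouched (2S) centre is not involved under these non-basic conditions.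

Step 7
Reactants: 13 (2S)-5,7-bis(benzyloxy)-2-[4-(benzyloxy)phenyl]-8-{5,7-bis(benzyloxy)-2-[4-(benzyloxy)phenyl]-4-oxo-4H-chromen-8-yl}chroman-4-one
Product: 14 (2S)-5,7-dihydroxy-8-[5,7-dihydroxy-2-(4-hydroxyphenyl)-4-oxo-4H-chromen-8-yl]-2-(4-hydroxyphenyl)chroman-4-one
Conditions: H2 (1 atm), Pd/C (10 wt%), THF–MeOH, rt
Reagents that add atoms: none
Why: Hydrogenolysis of aryl benzyl ethers on palladium under neutral conditions frees all six phenols without acid or base, so the flavanone cannot open to the chalcone and racemise, while the vinylogous-ester C2''=C3'' bond and the ring C–O bond of the flavanone are reduced much more slowly and the reaction is stopped once the benzyl groups are gone.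

**Compound list**

1 | 2',4',6'-trihydroxyacetophenone | CC(=O)c1c(O)cc(O)cc1O | starting material
2 | benzyl bromide | BrCc1ccccc1 | starting material
3 | 4',6'-bis(benzyloxy)-2'-hydroxyacetophenone | CC(=O)c1c(O)cc(OCc2ccccc2)cc1OCc1ccccc1 | intermediate
4 | benzyltrimethylammonium dichloroiodate | C[N+](C)(C)Cc1ccccc1.Cl[I-]Cl | starting material
5 | 4',6'-bis(benzyloxy)-2'-hydroxy-3'-iodoacetophenone | CC(=O)c1c(O)c(I)c(OCc2ccccc2)cc1OCc1ccccc1 | intermediate
6 | N,N-dimethylformamide dimethyl acetal | COC(OC)N(C)C | starting material
7 | (E)-1-[4,6-bis(benzyloxy)-2-hydroxy-3-iodophenyl]-3-(dimethylamino)prop-2-en-1-one (enaminone, not isolated) | CN(C)/C=C/C(=O)c1c(O)c(I)c(OCc2ccccc2)cc1OCc1ccccc1 | intermediate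
8 | 5,7-bis(benzyloxy)-8-iodochromen-4-one | O=c1ccoc2c(I)c(OCc3ccccc3)cc(OCc3ccccc3)c12 | intermediate
9 | 5,5',7,7'-tetrakis(benzyloxy)-8,8'-bichromone (axial racemate) | O=c1ccoc2c1c(OCc1ccccc1)cc(OCc1ccccc1)c2-c1c(OCc2ccccc2)cc(OCc2ccccc2)c2c(=O)ccoc12 | intermediate
10 | 4-(benzyloxy)phenylboronic acid | OB(O)c1ccc(OCc2ccccc2)cc1 | starting material
11 | (2S)-5,7-bis(benzyloxy)-2-[4-(benzyloxy)phenyl]-8-[5,7-bis(benzyloxy)-4-oxo-4H-chromen-8-yl]chroman-4-one (mono-adduct, not isolated) | O=C1C[C@@H](c2ccc(OCc3ccccc3)cc2)Oc2c1c(OCc1ccccc1)cc(OCc1ccccc1)c2-c1c(OCc2ccccc2)cc(OCc2ccccc2)c2c(=O)ccoc12 | intermediate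
12 | (2S,2''S)-5,5'',7,7''-tetrakis(benzyloxy)-2,2''-bis[4-(benzyloxy)phenyl]-8,8''-bichroman-4,4''-dione | O=C1C[C@@H](c2ccc(OCc3ccccc3)cc2)Oc2c1c(OCc1ccccc1)cc(OCc1ccccc1)c2-c1c(OCc2ccccc2)cc(OCc2ccccc2)c2C(=O)C[C@@H](c3ccc(OCc4ccccc4)cc3)Oc12 | intermediate
13 | (2S)-5,7-bis(benzyloxy)-2-[4-(benzyloxy)phenyl]-8-{5,7-bis(benzyloxy)-2-[4-(benzyloxy)phenyl]-4-oxo-4H-chromen-8-yl}chroman-4-one | O=C1C[C@@H](c2ccc(OCc3ccccc3)cc2)Oc2c1c(OCc1ccccc1)cc(OCc1ccccc1)c2-c1c(OCc2ccccc2)cc(OCc2ccccc2)c2c(=O)cc(-c3ccc(OCc4ccccc4)cc3)oc12 | intermediate
14 | (2S)-5,7-dihydroxy-8-[5,7-dihydroxy-2-(4-hydroxyphenyl)-4-oxo-4H-chromen-8-yl]-2-(4-hydroxyphenyl)chroman-4-one | O=C1C[C@@H](c2ccc(O)cc2)Oc2c1c(O)cc(O)c2-c1c(O)cc(O)c2c(=O)cc(-c3ccc(O)cc3)oc12 | target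

**Step count and risks**

Total step count: 7. Longest linear sequence: 7 steps (1 to 14).

Steps most likely to fail:

Step 5. The second insertion may stall at the electron-rich pyranone beside the crowded biaryl axis while the electron-rich boronic acid is lost to protodeboronation, or face selection may erode for one axial form of 9 (mismatched pairing). The fallback inverts the order of bond formation. It sets out from iodochromone 8, which is arylated as an unhindered monomer with 10 under the same Pd(OCOCF3)2/(R)-t-BuPyOx conditions; the cycle stays at divalent palladium, so the C–I bond should not be engaged. This should give (2S)-5,7-bis(benzyloxy)-2-[4-(benzyloxy)phenyl]-8-iodochroman-4-one F1. Two molecules of F1 are then joined by Ullmann homocoupling (activated Cu powder, DMF, lowest temperature that sustains coupling, about 130 °C), and removal of the heterochiral diastereomer brings the route back at 12.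

Step 6. Oxidation may run on to the bis-flavone, or DDQ at 100 °C may begin to cleave benzyl ethers before a useful conversion is reached. The fallback sets out from 12 and fixes the stoichiometry at low temperature instead of by stopping a hot oxidation. Soft enolisation with TMSOTf (0.9 equiv) and Et3N in CH2Cl2 at −78 to 0 °C should give the mono-silyl enol ether (2S)-5,7-bis(benzyloxy)-2-[4-(benzyloxy)phenyl]-8-{(2S)-5,7-bis(benzyloxy)-2-[4-(benzyloxy)phenyl]-4-(trimethylsilyloxy)-2H-chromen-8-yl}chroman-4-one F2. Saegusa–Ito oxidation of F2 with Pd(OAc)2 in MeCN at rt then desaturates only the silylated half and returns to the route at 13; unchanged 12 is recovered.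

Step 4. Reductive loss of iodine may outrun coupling at the doubly ortho-substituted C8, or the pyranone may be opened by amine released from hot DMF. The fallback sets out from 8 and replaces the reductive homocoupling by a cross-coupling of a nucleophile–electrophile pair. Half of 8 is converted by Miyaura borylation (PdCl2(dppf), bis(pinacolato)diboron, KOAc, dioxane, 90 °C) into 5,7-bis(benzyloxy)-8-(4,4,5,5-tetramethyl-1,3,2-dioxaborolan-2-yl)chromen-4-one F3. Suzuki–Miyaura coupling of F3 with the other half of 8 (Pd(OAc)2, SPhos, anhydrous K3PO4, toluene, 100 °C) returns to the route at 9.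

Further compounds
F1 | step 5 | (2S)-5,7-bis(benzyloxy)-2-[4-(benzyloxy)phenyl]-8-iodochroman-4-one | O=C1C[C@@H](c2ccc(OCc3ccccc3)cc2)Oc2c(I)c(OCc3ccccc3)cc(OCc3ccccc3)c12
F2 | step 6 | mono(trimethylsilyl enol ether) of 12 | O=C1C[C@@H](c2ccc(OCc3ccccc3)cc2)Oc2c1c(OCc1ccccc1)cc(OCc1ccccc1)c2-c1c(OCc2ccccc2)cc(OCc2ccccc2)c2C(O[Si](C)(C)C)=C[C@@H](c3ccc(OCc4ccccc4)cc3)Oc12
F3 | step 4 | 5,7-bis(benzyloxy)-8-(4,4,5,5-tetramethyl-1,3,2-dioxaborolan-2-yl)chromen-4-one | O=c1ccoc2c(B3OC(C)(C)C(C)(C)O3)c(OCc3ccccc3)cc(OCc3ccccc3)c12
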